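**Plan**

- Guaiane numbering is used for both C15 halves, with primes for the half that holds the spiro carbon. The central cyclohexene C2–C1=C10–C14–C15'–C4' has a ring alkene (C1=C10) opposite a spiro carbon (C4') that sits next to a ketone (C3'=O). This is a Diels–Alder retron, and both halves are the same guaianolide.
- Retrosynthesis: the O–Si bond of a silyl helper on O2 is cut first, then C2–C4' and C14–C15' together in one [4+2] cut. This gives the dienophile dehydrozaluzanin C (C4'=C15') and a diene C2=C1–C10=C14 of the same skeleton, held s-cis because C1–C10 is a bond of the seven-membered ring and already carrying the C2 oxygen (a silylated diosphenol).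
- Forward: the six rings of the two 5-7-5 tricycles come intact from dehydrocostus lactone. C3 is oxidised to the ketone; part of the ketone is oxygenated at C2, oxidised to the diosphenol and silylated. The cyclohexene is closed last by joining the two monomers, and desilylation ends the route.
- Stereochemistry: C1', C5', C6', C7', C5, C6 and C7 come from the starting material. C4' and C2 are set together in the cycloaddition (convex α face of the dienophile, ketone endo, hence β face of the diene).

Key step: step 7

Assumption: dehydrocostus lactone, an isolated enantiopure sesquiterpene lactone sold by fine-chemical suppliers, is taken as the commercially available starting material.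

**Route**

Step 1
Reactants: 1 dehydrocostus lactone
Product: 2 isozaluzanin C (3α-hydroxy derivative of 1)
Conditions: SeO2 (0.5 equiv), tBuOOH (2 equiv), CH2Cl2, rt
Reagents that add atoms: tert-butyl hydroperoxide, CC(C)(C)OO (source of the new oxygen atom, passed on by the catalyst selenium dioxide, O=[Se]=O)
Why: The SeO2/tBuOOH allylic oxidation (ene reaction, then [2,3]-sigmatropic shift) should attack the 4(15)-alkene at its ring CH2 (C3) from the convex α face while the electron-poor α-methylene lactone stays inert, and the C3 configuration does not matter because C3 becomes a ketone in step 2.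

Step 2
Reactants: 2 isozaluzanin C
Product: 3 dehydrozaluzanin C (3-oxo derivative of 1)
Conditions: Dess–Martin periodinane (1.3 equiv), CH2Cl2, rt
Reagents that add atoms: none
Why: Dess–Martin oxidation of the allylic alcohol should give the exo-methylene cyclopentanone under near-neutral conditions that do not move the exocyclic alkenes into the rings.

Step 3
Reactants: 3 dehydrozaluzanin C
Product: 4 3-(triethylsilyloxy)guaia-2,4(15),10(14),11(13)-tetraen-12,6α-olide (TES dienol ether of 3)
Conditions: TESOTf (1.2 equiv), Et3N (2.5 equiv), CH2Cl2, −78 °C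
Reagents that add atoms: triethylsilyl trifluoromethanesulfonate, CC[Si](CC)(CC)OS(=O)(=O)C(F)(F)F
Why: Soft enolisation and O-silylation can only go toward C2, the sole α-carbon with hydrogen (C4 is the alkene carbon), so a single 2-silyloxy-1,3-diene should form without touching C1 or C5.

Step 4
Reactants: 4 TES dienol ether of 3
Product: 6 2α-hydroxydehydrozaluzanin C, via silyloxy epoxide 5 (not isolated)
Conditions: DMDO (1.05 equiv, acetone), CH2Cl2, −78 °C; then aq. HCl (cat.), THF, 0 °C
Reagents that add atoms: dimethyldioxirane, CC1(C)OO1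
Why: In this Rubottom oxidation the silyl enol ether is by far the most electron-rich alkene and should be epoxidised at C2=C3 from the convex α face (anti to C10), and acid opens the silyloxy epoxide to the α'-hydroxy enone; the new C2 centre is erased in step 5.

Step 5
Reactants: 6 2α-hydroxydehydrozaluzanin C
Product: 8 2-hydroxy-3-oxoguaia-1,4(15),10(14),11(13)-tetraen-12,6α-olide (diosphenol), via 2,3-dione 7 (not isolated)
Conditions: Dess–Martin periodinane (1.2 equiv), CH2Cl2, 0 °C to rt
Reagents that add atoms: none
Why: Dess–Martin oxidation of the α-ketol gives the cyclopentane-1,2-dione, which should enolise at once and only toward C1 (C4 has no hydrogen), the usual enol preference of cyclopentane-1,2-diones being reinforced by conjugation with the 10(14)-alkene.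

Step 6
Reactants: 8 diosphenol
Product: 9 2-(triethylsilyloxy)-3-oxoguaia-1,4(15),10(14),11(13)-tetraen-12,6α-olide (silyloxy diene)
Conditions: TESCl (1.2 equiv), imidazole (2 equiv), CH2Cl2, 0 °C
Reagents that add atoms: chlorotriethylsilane, CC[Si](Cl)(CC)CC
Why: O-silylation of the acidic diosphenol hydroxyl is a standard silyl ether formation, and the silyl group locks the 1-oxy diene, blocks the [1,5]-hydrogen shift from O–H to C14 that would destroy it, and keeps its HOMO high.

Step 7
Reactants: 9 silyloxy diene and 3 dehydrozaluzanin C (dienophile)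
Product: 10 O-triethylsilyl ether of 11
Conditions: 3 (3 equiv), BHT (5 mol %), PhMe (1 M), 70 °C, dark, Ar
Reagents that add atoms: none
Why: A thermal, concerted but asynchronous normal-demand [4+2] cycloaddition joins the 1-silyloxy diene C2=C1–C10=C14 of 9 (HOMO raised by O2, s-cis by the ring bond C1–C10) to the exo-methylene ketone C4'=C15' of 3, the open CH2–CH2 bond C14–C15' running ahead of the crowded C2–C4' bond; the closest known reaction types are Diels–Alder additions of 1-silyloxy dienes to α-methylene ketones and the thermal dimerisation of cross-conjugated dienones with α-methylene cyclopentanones. The one ring closed is the central cyclohexene (C2, C1, C10, C14, C15', C4'), by intermolecular suprafacial–suprafacial [4+2] closure, which makes C4' a spiro atom. C4' is controlled by the dienophile face: the diene must come to the convex α face of the cis-fused hydroazulenone (the side of H1' and H5'), because the cycloheptane and its lactone hang from β bonds. C2 is controlled by the diene face, which is tied to the endo/exo choice: with the α face of 3 engaged, only bonding on the β face of 9 (anti to H5) puts the slim C3'=O/C2'H2 edge of the cyclopentanone under the diene (endo) and the bulky C5' edge outside, and this leaves the silyloxy group α at C2. Regiochemistry follows the ortho rule (oxygen-bearing C2 to carbonyl-bearing C4', terminal C14 to the β-carbon C15'); chemoselectivity rests on the ketone-activated exo-methylene of 3 being a much better dienophile than either α-methylene lactone, and the excess of 3 holds back self-dimerisation of 9 through its own C4=C15.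

Step 8
Reactants: 10 O-triethylsilyl ether of 11
Product: 11 target
Conditions: HF·pyridine, THF/pyridine, 0 °C to rt
Reagents that add atoms: none
Why: Fluoride-mediated Si–O cleavage under acidic, non-basic conditions should free the tertiary alcohol without retro-aldol cleavage of the C2(OH)–C4'–C3'=O unit and without conjugate addition to the α-methylene lactones.

**Compound list**

1 | dehydrocostus lactone (1α,5α,7α-H,6β-H-guaia-4(15),10(14),11(13)-trien-12,6α-olide) | C=C1CC[C@H]2C(=C)CC[C@H]3C(=C)C(=O)O[C@@H]3[C@H]21 | starting material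
2 | isozaluzanin C (3α-hydroxy derivative of 1) | C=C1[C@H](O)C[C@H]2C(=C)CC[C@H]3C(=C)C(=O)O[C@@H]3[C@H]21 | intermediate
3 | dehydrozaluzanin C (3-oxo derivative of 1) | C=C1C(=O)C[C@H]2C(=C)CC[C@H]3C(=C)C(=O)O[C@@H]3[C@H]21 | intermediate
4 | 3-(triethylsilyloxy)guaia-2,4(15),10(14),11(13)-tetraen-12,6α-olide | C=C1C(O[Si](CC)(CC)CC)=C[C@H]2C(=C)CC[C@H]3C(=C)C(=O)O[C@@H]3[C@H]21 | intermediate
5 | 2α,3α-epoxy-3β-(triethylsilyloxy)guaia-4(15),10(14),11(13)-trien-12,6α-olide (silyloxy epoxide) | C=C1[C@]2(O[Si](CC)(CC)CC)O[C@@H]2[C@H]3C(=C)CC[C@H]4C(=C)C(=O)O[C@@H]4[C@H]31 | intermediate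
6 | 2α-hydroxydehydrozaluzanin C | C=C1C(=O)[C@H](O)[C@H]2C(=C)CC[C@H]3C(=C)C(=O)O[C@@H]3[C@H]21 | intermediate
7 | 2,3-dioxoguaia-4(15),10(14),11(13)-trien-12,6α-olide (keto form) | C=C1C(=O)C(=O)[C@H]2C(=C)CC[C@H]3C(=C)C(=O)O[C@@H]3[C@H]21 | intermediate
8 | 2-hydroxy-3-oxoguaia-1,4(15),10(14),11(13)-tetraen-12,6α-olide (diosphenol) | C=C1C(=O)C(O)=C2C(=C)CC[C@H]3C(=C)C(=O)O[C@@H]3[C@H]21 | intermediate
9 | 2-(triethylsilyloxy)-3-oxoguaia-1,4(15),10(14),11(13)-tetraen-12,6α-olide | C=C1C(=O)C(O[Si](CC)(CC)CC)=C2C(=C)CC[C@H]3C(=C)C(=O)O[C@@H]3[C@H]21 | intermediate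
10 | O-triethylsilyl ether of 11 (2α-silyloxy; C2–C4' bond β at C2 and α at C4') | C=C1C(=O)[C@]2(O[Si](CC)(CC)CC)C3=C(CC[C@H]4C(=C)C(=O)O[C@@H]4[C@@H]13)CC[C@]21C(=O)C[C@H]2C(=C)CC[C@H]3C(=C)C(=O)O[C@@H]3[C@H]21 | intermediate
11 | target: spiro-linked guaianolide dimer, 2α-hydroxy, C1=C10, bonds C2–C4' (β at C2, α at C4') and C14–C15' (β at C4') | C=C1C(=O)[C@]2(O)C3=C(CC[C@H]4C(=C)C(=O)O[C@@H]4[C@@H]13)CC[C@]21C(=O)C[C@H]2C(=C)CC[C@H]3C(=C)C(=O)O[C@@H]3[C@H]21 | target

**Count**

Total steps: 8. Longest linear sequence: 8 steps (1 to 11); compound 3 is used twice, in step 3 and as the partner in step 7.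

**Steps most likely to fail**

Step 7. Bond formation between two fully substituted carbons (C2 and C4') may be slow, so that self-dimerisation of the diene or of the dienophile competes. The diene-face selectivity may be lower than argued, or the silyl dienol ether may hydrolyse. The fallback moves the C2 oxygen to after the cycloaddition; it sets out from 4 and 3 and comes back at 11. Compound 4 is dehydrogenated by Saegusa–Ito oxidation (Pd(OAc)2, divalent palladium, MeCN, rt) to the cross-conjugated dienone 1,2-didehydrodehydrozaluzanin C F1, whose diene terminus C2 carries only hydrogen. F1 and an excess of 3 (PhMe, 60 °C) should undergo the same [4+2] addition to the 2-deoxy dimer F2. The doubly activated C2–H of F2 (α to C3=O, allylic to C1=C10) is removed with KN(SiMe3)2 (THF, −78 °C) to the potassium dienolate of the 2-deoxy dimer F3. 2-(Phenylsulfonyl)-3-phenyloxaziridine then hydroxylates its α-carbon to the potassium alkoxide of the target F4, which AcOH protonates to 11. Because C2 is planar in F3, the diene face used in the cycloaddition no longer matters; C2 is then fixed by the approach of the oxaziridine to the α face.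

Step 5. The α-ketol may over-oxidise with C2–C3 cleavage. The free diosphenol, which is diene and dienophile at once, may oligomerise, or may lose its diene by [1,5]-hydrogen shift to the ene-dione before it is silylated. The fallback never passes through the free diosphenol; it sets out from 6 and comes back at 9. The hydroxyl of 6 is silylated (TESCl, imidazole) to 2α-(triethylsilyloxy)dehydrozaluzanin C F5. Enolisation toward C2 (TESOTf, Et3N, −78 °C) gives the ene-diol bis-silyl ether 2,3-bis(triethylsilyloxy)guaia-2,4(15),10(14),11(13)-tetraen-12,6α-olide F6. Saegusa–Ito dehydrogenation (Pd(OAc)2, divalent palladium, MeCN) removes the silyl group on O3 and H1, which should give 9 directly.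

Step 4. Dimethyldioxirane may also epoxidise the 10(14)-alkene or the 4(15)-alkene of the diene, and the labile silyl dienol ether may hydrolyse back to 3 before it is oxidised. The fallback replaces enol ether epoxidation by enolate hydroxylation; it sets out from 3 and comes back at 6. Compound 3 is deprotonated at C2 with LiN(SiMe3)2 (THF, −78 °C) to the lithium enolate of dehydrozaluzanin C F7. 2-(Phenylsulfonyl)-3-phenyloxaziridine hydroxylates it from the convex face to the lithium alkoxide of 2α-hydroxydehydrozaluzanin C F8, and aqueous NH4Cl gives 6.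

**Further compounds**

F1 | step 7 | 1,2-didehydrodehydrozaluzanin C (3-oxoguaia-1,4(15),10(14),11(13)-tetraen-12,6α-olide) | C=C1C(=O)C=C2C(=C)CC[C@H]3C(=C)C(=O)O[C@@H]3[C@H]21
F2 | step 7 | 2-deoxy dimer (11 with H in place of OH at C2, H α) | C=C1C(=O)[C@@H]2C3=C(CC[C@H]4C(=C)C(=O)O[C@@H]4[C@@H]13)CC[C@]21C(=O)C[C@H]2C(=C)CC[C@H]3C(=C)C(=O)O[C@@H]3[C@H]21
F3 | step 7 | potassium dienolate of the 2-deoxy dimer (O3–C3=C2–C1=C10) | C=C1C([O-])=C2C3=C(CC[C@H]4C(=C)C(=O)O[C@@H]4[C@@H]13)CC[C@]21C(=O)C[C@H]2C(=C)CC[C@H]3C(=C)C(=O)O[C@@H]3[C@H]21.[K+]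
F4 | step 7 | potassium alkoxide of the target | C=C1C(=O)[C@]2([O-])C3=C(CC[C@H]4C(=C)C(=O)O[C@@H]4[C@@H]13)CC[C@]21C(=O)C[C@H]2C(=C)CC[C@H]3C(=C)C(=O)O[C@@H]3[C@H]21.[K+]
F5 | step 5 | 2α-(triethylsilyloxy)dehydrozaluzanin C | C=C1C(=O)[C@H](O[Si](CC)(CC)CC)[C@H]2C(=C)CC[C@H]3C(=C)C(=O)O[C@@H]3[C@H]21
F6 | step 5 | 2,3-bis(triethylsilyloxy)guaia-2,4(15),10(14),11(13)-tetraen-12,6α-olide | C=C1C(O[Si](CC)(CC)CC)=C(O[Si](CC)(CC)CC)[C@H]2C(=C)CC[C@H]3C(=C)C(=O)O[C@@H]3[C@H]21
F7 | step 4 | lithium enolate of dehydrozaluzanin C | C=C1C([O-])=C[C@H]2C(=C)CC[C@H]3C(=C)C(=O)O[C@@H]3[C@H]21.[Li+]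
F8 | step 4 | lithium alkoxide of 2α-hydroxydehydrozaluzanin C | C=C1C(=O)[C@H]([O-])[C@H]2C(=C)CC[C@H]3C(=C)C(=O)O[C@@H]3[C@H]21.[Li+]
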